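**Retrosynthetic overview**
1. Two features carry the plan. O1 of ring C joins the primary carbon C2 to C8a of ring A, which lies ortho to the C4 side chain. C3, the only stereocentre, has no acidic hydrogen while C4 is a protected carbinol and not a ketone.
2. Endgame at C4: the ketone appears only in the last three steps (hydrolysis of the C4 triethylsilyl ether, non-basic oxidation, fluoride cleavage of three aryl silyl ethers).
3. Ring C is the only ring made (rings A and B come from two benzaldehydes). It is closed at O1–C8a by palladium-catalysed intramolecular etherification of an aryl bromide with the C2 hydroxyl.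
4. C3–C4 and both stereocentres: Evans syn aldol of the ring-B arylacetyl imide of (S)-4-benzyl-2-oxazolidinone with 2-bromo-4-silyloxybenzaldehyde, then O-silylation and reductive removal of the auxiliary.
5. Ring-B acid: 2,3,4-trihydroxybenzaldehyde, 4-O-prenylation, aromatic Claisen rearrangement (1,1-dimethylallyl to C5'), O-methylation, change to silyl ethers, one-carbon homologation.

Key step: step 15

Remark on the chemistry: the SMILES is read as the (3R)-isoflavanone, and the dibutylboron enolate of the arylacetyl imide is taken to form with Z geometry, as N-acyl oxazolidinones do.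

Abbreviations: TBS = tert-butyldimethylsilyl; TES = triethylsilyl; MOM = methoxymethyl; ArB = 2,3-bis(TBS-oxy)-4-methoxy-5-(2-methylbut-3-en-2-yl)phenyl; ArA = 2-bromo-4-(TBS-oxy)phenyl. Isoflavanone numbering is used (O1, C2, C3, C4, C4a–C8a; primed numbers for ring B).

**Route**

Step 1
Reactants: 1 2,3,4-trihydroxybenzaldehyde; 2 prenyl bromide (1-bromo-3-methylbut-2-ene)
Product: 3 2,3-dihydroxy-4-(3-methylbut-2-enyloxy)benzaldehyde
Conditions: NaHCO3, DMF, rt → 40 °C
Reagents that add atoms: none
Why: Williamson ether synthesis in which the weak base should ionise only the 4-hydroxyl (para to the formyl group and the most acidic), while the 2-hydroxyl is held in a hydrogen bond to the carbonyl oxygen.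

Step 2
Reactants: 3 2,3-dihydroxy-4-(3-methylbut-2-enyloxy)benzaldehyde
Product: 4 2,3-bis(methoxymethoxy)-4-(3-methylbut-2-enyloxy)benzaldehyde
Conditions: MOMCl, iPr2NEt, CH2Cl2, 0 → 40 °C
Reagents that add atoms: chloromethyl methyl ether, COCCl
Why: O-alkylation of both phenols to methoxymethyl acetals, which cannot migrate to the neighbouring oxygen that is set free in the next step and which withstand heat and base.

Step 3
Reactants: 4 2,3-bis(methoxymethoxy)-4-(3-methylbut-2-enyloxy)benzaldehyde
Product: 5 4-hydroxy-2,3-bis(methoxymethoxy)-5-(2-methylbut-3-en-2-yl)benzaldehyde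
Conditions: PhNEt2, 190 °C, argon
Reagents that add atoms: none
Why: Aromatic Claisen rearrangement ([3,3]-sigmatropic shift) delivers the allyl unit with inversion of its ends to C5, the only ortho carbon that bears hydrogen, and tautomerisation of the dienone restores the phenol.

Step 4
Reactants: 5 4-hydroxy-2,3-bis(methoxymethoxy)-5-(2-methylbut-3-en-2-yl)benzaldehyde
Product: 6 4-methoxy-2,3-bis(methoxymethoxy)-5-(2-methylbut-3-en-2-yl)benzaldehyde
Conditions: MeI, K2CO3, DMF, rt
Reagents that add atoms: iodomethane, CI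
Why: Williamson methylation of the single free phenol, whose phenoxide is stabilised by the para formyl group and reacts readily with the small electrophile despite the flanking tertiary alkyl group.

Step 5
Reactants: 6 4-methoxy-2,3-bis(methoxymethoxy)-5-(2-methylbut-3-en-2-yl)benzaldehyde
Product: 7 2,3-dihydroxy-4-methoxy-5-(2-methylbut-3-en-2-yl)benzaldehyde
Conditions: 2 M aq HCl, MeOH, 45 °C
Reagents that add atoms: none
Why: Acid-catalysed acetal exchange to methanol removes both methoxymethyl groups, and the side-chain alkene is safe because its only ortho oxygen is the methyl ether.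

Step 6
Reactants: 7 2,3-dihydroxy-4-methoxy-5-(2-methylbut-3-en-2-yl)benzaldehyde
Product: 8 2,3-bis(tert-butyldimethylsilyloxy)-4-methoxy-5-(2-methylbut-3-en-2-yl)benzaldehyde (ArB–CHO)
Conditions: TBSCl, imidazole, DMAP (cat.), DMF, 40 °C
Reagents that add atoms: tert-butyldimethylsilyl chloride, CC(C)(C)[Si](C)(C)Cl
Why: Imidazole-promoted silylation of both phenols installs the groups that can be removed at the end by fluoride without base.

Step 7
Reactants: 8 ArB–CHO
Product: 9 1-ArB-2-methoxyethene (E/Z mixture)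
Conditions: Ph3P(CH2OMe)Cl, NaN(SiMe3)2, THF, 0 °C; then 8, 0 °C → rt
Reagents that add atoms: (methoxymethyl)triphenylphosphonium chloride, COC[P+](c1ccccc1)(c1ccccc1)c1ccccc1.[Cl-]
Why: Wittig olefination with the methoxymethylene ylide adds the one carbon needed, and the non-nucleophilic amide base does not attack the aryl silyl ethers.

Step 8
Reactants: 9 1-ArB-2-methoxyethene
Product: 10 2-ArB-acetaldehyde
Conditions: 88 % aq HCO2H, CH2Cl2, 0 °C → rt
Reagents that add atoms: water, O
Why: Acid-catalysed enol ether hydrolysis (protonation at the benzylic carbon, addition of water, loss of methanol) under a carboxylic acid that is too weak to cleave aryl TBS ethers.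

Step 9
Reactants: 10 2-ArB-acetaldehyde
Product: 11 2-ArB-acetic acid
Conditions: NaClO2, NaH2PO4, 2-methyl-2-butene, t-BuOH/H2O, 0 °C → rt
Reagents that add atoms: sodium chlorite, [Na+].[O-]Cl=O
Why: Pinnick oxidation converts the aldehyde to the acid, with the sacrificial alkene taking up hypochlorous acid so that the electron-rich ring and the side-chain vinyl group are spared.

Step 10
Reactants: 11 2-ArB-acetic acid; 12 (S)-4-benzyl-2-oxazolidinone
Product: 14 (S)-4-benzyl-3-(2-ArB-acetyl)oxazolidin-2-one, via mixed pivalic anhydride 13 (not isolated)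
Conditions: PivCl, Et3N, THF, −20 °C; then LiCl, 12, −20 °C → rt
Reagents that add atoms: none
Why: N-acylation of the oxazolidinone through the mixed anhydride, which is attacked at the less hindered arylacetyl carbonyl under conditions mild enough for the aryl silyl ethers.

Step 11
Reactants: 15 2-bromo-4-hydroxybenzaldehyde
Product: 16 2-bromo-4-(tert-butyldimethylsilyloxy)benzaldehyde (ArA–CHO)
Conditions: TBSCl, imidazole, DMF, rt
Reagents that add atoms: tert-butyldimethylsilyl chloride, CC(C)(C)[Si](C)(C)Cl
Why: Standard silylation of the phenol so that the aldehyde can meet the boron enolate without an acidic hydrogen.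

Step 12
Reactants: 14 (S)-4-benzyl-3-(2-ArB-acetyl)oxazolidin-2-one; 16 ArA–CHO
Product: 19 (S)-4-benzyl-3-[(2S,3S)-3-ArA-2-ArB-3-hydroxypropanoyl]oxazolidin-2-one, via dibutylboron Z-enolate 17 (not isolated), via dibutylboron aldolate 18 (not isolated)
Conditions: Bu2BOTf, iPr2NEt, CH2Cl2, −78 → 0 °C; then 16, −78 → 0 °C; pH 7 buffer, MeOH, 30 % H2O2, 0 °C
Reagents that add atoms: none
Why: Evans syn aldol reaction in which the Z-enolate reacts through a chair (Zimmerman–Traxler) transition state with the imide carbonyl turned away from the enolate oxygen, and the aldehyde adds to the face remote from the benzyl group, which sets both new centres (C3 and C4 of the isoflavanone) as 2S,3S syn.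

Step 13
Reactants: 19 (S)-4-benzyl-3-[(2S,3S)-3-ArA-2-ArB-3-hydroxypropanoyl]oxazolidin-2-one
Product: 20 (S)-4-benzyl-3-[(2S,3S)-3-ArA-2-ArB-3-(triethylsilyloxy)propanoyl]oxazolidin-2-one
Conditions: TESOTf, 2,6-lutidine, CH2Cl2, −78 → 0 °C
Reagents that add atoms: triethylsilyl trifluoromethanesulfonate, CC[Si](CC)(CC)OS(=O)(=O)C(F)(F)F
Why: Silylation with the reactive triflate and a hindered base caps the carbinol at low temperature before retro-aldol cleavage can set in, with a group more acid-labile than the aryl TBS ethers.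

Step 14
Reactants: 20 (S)-4-benzyl-3-[(2S,3S)-3-ArA-2-ArB-3-(triethylsilyloxy)propanoyl]oxazolidin-2-one
Product: 21 (2R,3S)-3-ArA-2-ArB-3-(triethylsilyloxy)propan-1-ol
Conditions: LiBH4, MeOH (1 equiv), Et2O, 0 °C
Reagents that add atoms: none
Why: Reductive cleavage of the imide by LiBH4 at the exocyclic carbonyl gives the primary alcohol without touching either stereocentre (the descriptor at C2 changes to R only because CH2OH ranks below the carbinol carbon).

Step 15
Reactants: 21 (2R,3S)-3-ArA-2-ArB-3-(triethylsilyloxy)propan-1-ol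
Product: 22 (3R,4S)-7-(TBS-oxy)-3-ArB-4-(triethylsilyloxy)chroman (trans)
Conditions: Pd(OAc)2 (5 mol %), 2-(di-tert-butylphosphino)-1,1'-binaphthyl (6 mol %), K3PO4, toluene, 80 °C
Reagents that add atoms: none
Why: Zerovalent palladium, formed in the flask from Pd(OAc)2 and the phosphine, inserts into the C8a–Br bond; the C2 hydroxyl is deprotonated by K3PO4 at the divalent palladium centre and displaces bromide to give a seven-membered aryl(alkoxo)palladium ring (Pd, O1, C2, C3, C4, C4a, C8a), from which C–O reductive elimination forms O1–C8a. The closest known reaction type is the palladium-catalysed intramolecular etherification of ortho-bromoaryl alkanols to chromans (Buchwald–Hartwig C–O coupling). Ring C closes in a six-membered exo mode at the sp2 carbon C8a, the bromide leaving outside the new ring. No stereocentre is formed: C3 and C4 come unchanged from the aldol, the syn chain becoming the trans ring, and because C4 is a silyl ether and not a carbonyl the base cannot epimerise C3. The step needs O-arylation to win over β-hydride elimination of the primary alkoxide, which the bulky electron-rich phosphine secures by speeding reductive elimination. It also needs a single reacting oxygen, which the substrate secures because only the C2 hydroxyl is free and only it reaches C8a through a six-membered ring.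

Step 16
Reactants: 22 (3R,4S)-7-(TBS-oxy)-3-ArB-4-(triethylsilyloxy)chroman
Product: 23 (3R,4S)-7-(TBS-oxy)-3-ArB-chroman-4-ol
Conditions: AcOH/THF/H2O (3:1:1), rt
Reagents that add atoms: none
Why: Acid-catalysed hydrolysis of the alkyl triethylsilyl ether, which is far more acid-labile than aryl TBS ethers, and water is chosen over an alcohol so that any ionisation at the activated benzylic C4 only returns the carbinol, whose configuration no longer matters.

Step 17
Reactants: 23 (3R,4S)-7-(TBS-oxy)-3-ArB-chroman-4-ol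
Product: 24 (3R)-7-(TBS-oxy)-3-ArB-chroman-4-one
Conditions: Dess–Martin periodinane, pyridine, CH2Cl2, 0 °C → rt; pH 7 work-up
Reagents that add atoms: none
Why: Dess–Martin oxidation of the secondary benzylic alcohol runs under near-neutral conditions, so the newly acidic C3 hydrogen should not exchange, and the still silylated catechol cannot be oxidised.

Step 18
Reactants: 24 (3R)-7-(TBS-oxy)-3-ArB-chroman-4-one
Product: 25 (3R)-3-[2,3-dihydroxy-4-methoxy-5-(2-methylbut-3-en-2-yl)phenyl]-7-hydroxychroman-4-one (target)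
Conditions: HF·pyridine, pyridine, THF, 0 °C → rt
Reagents that add atoms: none
Why: Fluoride-mediated cleavage of the three aryl silyl ethers in a weakly acidic medium, which frees the phenols without the base that would enolise the ketone and racemise C3.

**Compound list**
1 | 2,3,4-trihydroxybenzaldehyde | O=Cc1ccc(O)c(O)c1O | starting material
2 | prenyl bromide | CC(C)=CCBr | starting material
3 | 2,3-dihydroxy-4-(3-methylbut-2-enyloxy)benzaldehyde | O=Cc1ccc(OCC=C(C)C)c(O)c1O | intermediate
4 | 2,3-bis(methoxymethoxy)-4-(3-methylbut-2-enyloxy)benzaldehyde | O=Cc1ccc(OCC=C(C)C)c(OCOC)c1OCOC | intermediate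
5 | 4-hydroxy-2,3-bis(methoxymethoxy)-5-(2-methylbut-3-en-2-yl)benzaldehyde | C=CC(C)(C)c1cc(C=O)c(OCOC)c(OCOC)c1O | intermediate
6 | 4-methoxy-2,3-bis(methoxymethoxy)-5-(2-methylbut-3-en-2-yl)benzaldehyde | C=CC(C)(C)c1cc(C=O)c(OCOC)c(OCOC)c1OC | intermediate
7 | 2,3-dihydroxy-4-methoxy-5-(2-methylbut-3-en-2-yl)benzaldehyde | C=CC(C)(C)c1cc(C=O)c(O)c(O)c1OC | intermediate
8 | 2,3-bis(tert-butyldimethylsilyloxy)-4-methoxy-5-(2-methylbut-3-en-2-yl)benzaldehyde | C=CC(C)(C)c1cc(C=O)c(O[Si](C)(C)C(C)(C)C)c(O[Si](C)(C)C(C)(C)C)c1OC | intermediate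
9 | 1-ArB-2-methoxyethene (E/Z mixture) | C=CC(C)(C)c1cc(C=COC)c(O[Si](C)(C)C(C)(C)C)c(O[Si](C)(C)C(C)(C)C)c1OC | intermediate
10 | 2-ArB-acetaldehyde | C=CC(C)(C)c1cc(CC=O)c(O[Si](C)(C)C(C)(C)C)c(O[Si](C)(C)C(C)(C)C)c1OC | intermediate
11 | 2-ArB-acetic acid | C=CC(C)(C)c1cc(CC(=O)O)c(O[Si](C)(C)C(C)(C)C)c(O[Si](C)(C)C(C)(C)C)c1OC | intermediate
12 | (S)-4-benzyl-2-oxazolidinone | O=C1N[C@@H](Cc2ccccc2)CO1 | starting material
13 | mixed anhydride of 2-ArB-acetic acid and pivalic acid (not isolated) | C=CC(C)(C)c1cc(CC(=O)OC(=O)C(C)(C)C)c(O[Si](C)(C)C(C)(C)C)c(O[Si](C)(C)C(C)(C)C)c1OC | intermediate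
14 | (S)-4-benzyl-3-(2-ArB-acetyl)oxazolidin-2-one | C=CC(C)(C)c1cc(CC(=O)N2C(=O)OC[C@@H]2Cc2ccccc2)c(O[Si](C)(C)C(C)(C)C)c(O[Si](C)(C)C(C)(C)C)c1OC | intermediate
15 | 2-bromo-4-hydroxybenzaldehyde | O=Cc1ccc(O)cc1Br | starting material
16 | 2-bromo-4-(tert-butyldimethylsilyloxy)benzaldehyde | O=Cc1ccc(O[Si](C)(C)C(C)(C)C)cc1Br | intermediate
17 | dibutylboron Z-enolate of 14 (not isolated) | C=CC(C)(C)c1cc(/C=C(\OB(CCCC)CCCC)N2C(=O)OC[C@@H]2Cc2ccccc2)c(O[Si](C)(C)C(C)(C)C)c(O[Si](C)(C)C(C)(C)C)c1OC | intermediate
18 | dibutylboron aldolate of 19 (not isolated) | C=CC(C)(C)c1cc([C@H](C(=O)N2C(=O)OC[C@@H]2Cc2ccccc2)[C@H](OB(CCCC)CCCC)c2ccc(O[Si](C)(C)C(C)(C)C)cc2Br)c(O[Si](C)(C)C(C)(C)C)c(O[Si](C)(C)C(C)(C)C)c1OC | intermediate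
19 | (S)-4-benzyl-3-[(2S,3S)-3-ArA-2-ArB-3-hydroxypropanoyl]oxazolidin-2-one | C=CC(C)(C)c1cc([C@H](C(=O)N2C(=O)OC[C@@H]2Cc2ccccc2)[C@H](O)c2ccc(O[Si](C)(C)C(C)(C)C)cc2Br)c(O[Si](C)(C)C(C)(C)C)c(O[Si](C)(C)C(C)(C)C)c1OC | intermediate
20 | (S)-4-benzyl-3-[(2S,3S)-3-ArA-2-ArB-3-(triethylsilyloxy)propanoyl]oxazolidin-2-one | C=CC(C)(C)c1cc([C@H](C(=O)N2C(=O)OC[C@@H]2Cc2ccccc2)[C@H](O[Si](CC)(CC)CC)c2ccc(O[Si](C)(C)C(C)(C)C)cc2Br)c(O[Si](C)(C)C(C)(C)C)c(O[Si](C)(C)C(C)(C)C)c1OC | intermediate
21 | (2R,3S)-3-ArA-2-ArB-3-(triethylsilyloxy)propan-1-ol | C=CC(C)(C)c1cc([C@H](CO)[C@H](O[Si](CC)(CC)CC)c2ccc(O[Si](C)(C)C(C)(C)C)cc2Br)c(O[Si](C)(C)C(C)(C)C)c(O[Si](C)(C)C(C)(C)C)c1OC | intermediate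
22 | (3R,4S)-7-(TBS-oxy)-3-ArB-4-(triethylsilyloxy)chroman (trans) | C=CC(C)(C)c1cc([C@@H]2COc3cc(O[Si](C)(C)C(C)(C)C)ccc3[C@H]2O[Si](CC)(CC)CC)c(O[Si](C)(C)C(C)(C)C)c(O[Si](C)(C)C(C)(C)C)c1OC | intermediate
23 | (3R,4S)-7-(TBS-oxy)-3-ArB-chroman-4-ol | C=CC(C)(C)c1cc([C@@H]2COc3cc(O[Si](C)(C)C(C)(C)C)ccc3[C@H]2O)c(O[Si](C)(C)C(C)(C)C)c(O[Si](C)(C)C(C)(C)C)c1OC | intermediate
24 | (3R)-7-(TBS-oxy)-3-ArB-chroman-4-one | C=CC(C)(C)c1cc([C@@H]2COc3cc(O[Si](C)(C)C(C)(C)C)ccc3C2=O)c(O[Si](C)(C)C(C)(C)C)c(O[Si](C)(C)C(C)(C)C)c1OC | intermediate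
25 | (3R)-3-[2,3-dihydroxy-4-methoxy-5-(2-methylbut-3-en-2-yl)phenyl]-7-hydroxychroman-4-one | C=CC(C)(C)c1cc([C@@H]2COc3cc(O)ccc3C2=O)c(O)c(O)c1OC | target

**Step count**
Total: 18 steps. Longest linear sequence: 17 steps (steps 1–10 and 12–18, from compound 1).

**Steps most likely to fail**

Step 15. In the crowded palladacycle, β-hydride elimination from the palladium alkoxide may outrun C–O reductive elimination, so that the bromide is reduced and the primary carbinol oxidised. An aryl silyl group may also move to the primary alkoxide under the phosphate base. The fallback closes ring C at the other ether bond, O1–C2, by a Mitsunobu reaction. It sets out from 21: Miyaura borylation (B2pin2, KOAc, PdCl2(dppf), dioxane, 80 °C) should give the pinacol arylboronate F1. Oxidation (NaBO3·4H2O, THF/H2O, 0 °C → rt) should give the phenol F2. PPh3 and DIAD in THF at 0 °C should then displace the activated primary hydroxyl by the phenol oxygen, which returns the route to 22 with C3 and C4 untouched.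

Step 3. At 190 °C the new ortho-(1,1-dimethylallyl)phenol may react on, by an abnormal Claisen shift of the side chain or by ring closure of the phenol onto the alkene. The allyl group may also travel on to the para carbon with loss of the formyl group. The fallback introduces the tertiary allyl group by cross-coupling and not by rearrangement. It sets out from 1: methylation of the most acidic hydroxyl (MeI, NaHCO3, DMF) should give 2,3-dihydroxy-4-methoxybenzaldehyde F3. MOMCl and iPr2NEt should give the bis(methoxymethyl) ether F4. NBS in MeCN should give the 5-bromo compound F5, since C5 is para to O2, ortho to the methoxy group and meta to the formyl group. A γ-selective Suzuki–Miyaura coupling of F5 with prenylboronic acid pinacol ester (Pd(OAc)2, a bulky dialkylbiarylphosphine chosen for γ-selectivity, K3PO4, THF/H2O) would then return the route to 6.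

Step 16. The C4–O bond is benzylic and activated by O1 (ortho) and O7 (para), so it may ionise under acid; loss of the C3 proton would then give the isoflav-3-ene and destroy the stereocentre. If the hydrolysis is slow, the aryl silyl ethers may also begin to fall off. The fallback merges desilylation and oxidation. It sets out from 22: IBX in DMSO at rt cleaves triethylsilyl ethers in the presence of tert-butyldimethylsilyl ethers and oxidises the freed carbinol in the same flask, so the carbinol never accumulates. This should lead directly to 24, with no new compound on the way (F0).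

**Further compounds**
F1 | step 15 | (2R,3S)-2-ArB-3-[4-(TBS-oxy)-2-(4,4,5,5-tetramethyl-1,3,2-dioxaborolan-2-yl)phenyl]-3-(triethylsilyloxy)propan-1-ol | C=CC(C)(C)c1cc([C@H](CO)[C@H](O[Si](CC)(CC)CC)c2ccc(O[Si](C)(C)C(C)(C)C)cc2B2OC(C)(C)C(C)(C)O2)c(O[Si](C)(C)C(C)(C)C)c(O[Si](C)(C)C(C)(C)C)c1OC
F2 | step 15 | (2R,3S)-2-ArB-3-[2-hydroxy-4-(TBS-oxy)phenyl]-3-(triethylsilyloxy)propan-1-ol | C=CC(C)(C)c1cc([C@H](CO)[C@H](O[Si](CC)(CC)CC)c2ccc(O[Si](C)(C)C(C)(C)C)cc2O)c(O[Si](C)(C)C(C)(C)C)c(O[Si](C)(C)C(C)(C)C)c1OC
F3 | step 3 | 2,3-dihydroxy-4-methoxybenzaldehyde | O=Cc1ccc(OC)c(O)c1O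
F4 | step 3 | 4-methoxy-2,3-bis(methoxymethoxy)benzaldehyde | O=Cc1ccc(OC)c(OCOC)c1OCOC
F5 | step 3 | 5-bromo-4-methoxy-2,3-bis(methoxymethoxy)benzaldehyde | O=Cc1cc(Br)c(OC)c(OCOC)c1OCOC
F0 | step 16 | none | none
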